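**Retrosynthetic overview**
1. Target 8 (ring C closed last) ⇒ O1–C2 bond: oxidative C–O cyclisation of the 2',6'-dihydroxychalcone 6. Its two ortho hydroxyls are equivalent, so one closes ring C and the other is left as the 5-OH, with no protecting group or demethylation.
2. Chalcone 6 ⇒ Claisen–Schmidt condensation of ketone 4 with aldehyde 5, the only C–C bond formed; rings A and B are bought intact.
3. Ketone 4 ⇒ both aryl C–O bonds (future C5–OH and C8a–O1) come from the two ortho C–H bonds of 3',4',5'-trimethoxyacetophenone 1 by a twofold ketone-directed C–H oxygenation (key step).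

Assumption: agehoustin E is an achiral flavone with no stereocentre, so no enantioselective step is needed; the only stereo-elements on the way are the E alkene of 6 and the transient racemic flavanone 7.

**Step 1**
Reactants: 1 3',4',5'-trimethoxyacetophenone (1-(3,4,5-trimethoxyphenyl)ethan-1-one)
Product: 4 1-(2,6-dihydroxy-3,4,5-trimethoxyphenyl)ethan-1-one, via aryl mono(trifluoroacetate) 2 (not isolated), via aryl bis(trifluoroacetate) 3 (not isolated)
Conditions: Pd(OCOCF3)2 (10 mol %), PhI(OCOCF3)2 (2.5 equiv, two portions), CF3CO2H/(CF3CO)2O (4:1), 60 °C; then H2O/THF, rt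
Reagents that add atoms: [bis(trifluoroacetoxy)iodo]benzene, O=C(OI(OC(=O)C(F)(F)F)c1ccccc1)C(F)(F)F (source of both new oxygen atoms)
Why: Proposed new method: exhaustive (twofold) ketone-directed ortho-C–H oxygenation of one ring – carbonyl-assisted electrophilic palladation by divalent palladium trifluoroacetate gives a five-membered palladacycle, PhI(OCOCF3)2 oxidises it to tetravalent palladium and C–O reductive elimination gives aryl trifluoroacetate 2; (CF3CO)2O keeps the new oxygen capped as a non-chelating ester, so no phenol–carbonyl hydrogen bond shuts down the directing group, and the remaining ortho C–H is still para to a methoxy group, so a second palladation/oxidation gives 3, which water cleaves to 4; the ring has only two C–H bonds and both are the directed and the innately most nucleophilic sites, so no regioisomer can form; the closest known reaction type is the palladium- or ruthenium-catalysed ketone-directed mono-ortho-hydroxylation of aryl ketones in CF3CO2H/(CF3CO)2O, which to my knowledge has not been driven to double oxygenation of one ring.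

**Step 2**
Reactants: 4 1-(2,6-dihydroxy-3,4,5-trimethoxyphenyl)ethan-1-one; 5 2,4,5-trimethoxybenzaldehyde
Product: 6 (E)-1-(2,6-dihydroxy-3,4,5-trimethoxyphenyl)-3-(2,4,5-trimethoxyphenyl)prop-2-en-1-one
Conditions: KOH (50 % aq., 10 equiv), EtOH, Ar, rt, 48 h; then 1 M HCl, 0 °C
Reagents that add atoms: none
Why: Claisen–Schmidt (crossed aldol) condensation – the methyl-ketone enolate of the phenolate adds to the non-enolisable aldehyde and E1cB dehydration gives the conjugated, thermodynamically favoured E enone; no stereocentre is formed.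

**Step 3**
Reactants: 6 (E)-1-(2,6-dihydroxy-3,4,5-trimethoxyphenyl)-3-(2,4,5-trimethoxyphenyl)prop-2-en-1-one
Product: 8 agehoustin E = 5-hydroxy-6,7,8-trimethoxy-2-(2,4,5-trimethoxyphenyl)-4H-chromen-4-one, via racemic flavanone 7 (not isolated)
Conditions: I2 (10 mol %), DMSO, 130 °C, 3 h
Reagents that add atoms: none
Why: Iodine/DMSO oxidative cyclisation of a 2'-hydroxychalcone – oxa-Michael closure forms the O1–C2 bond (flavanone 7), α-iodination and loss of HI dehydrogenate C2–C3, and DMSO re-oxidises HI to I2; the two ortho hydroxyls of 6 are equivalent, so one flavone results and the spectator hydroxyl becomes the chelated 5-OH; ring A has no C–H left to iodinate and the C2 stereocentre of 7 disappears on aromatisation.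

**Compound list**
1 | 3',4',5'-trimethoxyacetophenone (1-(3,4,5-trimethoxyphenyl)ethan-1-one) | CC(=O)c1cc(OC)c(OC)c(OC)c1 | starting material
2 | 2-acetyl-4,5,6-trimethoxyphenyl 2,2,2-trifluoroacetate | CC(=O)c1cc(OC)c(OC)c(OC)c1OC(=O)C(F)(F)F | intermediate (not isolated)
3 | 2-acetyl-4,5,6-trimethoxy-1,3-phenylene bis(2,2,2-trifluoroacetate) | CC(=O)c1c(OC(=O)C(F)(F)F)c(OC)c(OC)c(OC)c1OC(=O)C(F)(F)F | intermediate (not isolated)
4 | 1-(2,6-dihydroxy-3,4,5-trimethoxyphenyl)ethan-1-one | CC(=O)c1c(O)c(OC)c(OC)c(OC)c1O | intermediate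
5 | 2,4,5-trimethoxybenzaldehyde | COc1cc(OC)c(C=O)cc1OC | starting material
6 | (E)-1-(2,6-dihydroxy-3,4,5-trimethoxyphenyl)-3-(2,4,5-trimethoxyphenyl)prop-2-en-1-one | COc1cc(OC)c(/C=C/C(=O)c2c(O)c(OC)c(OC)c(OC)c2O)cc1OC | intermediate
7 | racemic 5-hydroxy-6,7,8-trimethoxy-2-(2,4,5-trimethoxyphenyl)chroman-4-one | COc1cc(OC)c(C2CC(=O)c3c(O)c(OC)c(OC)c(OC)c3O2)cc1OC | intermediate (not isolated)
8 | agehoustin E, 5-hydroxy-6,7,8-trimethoxy-2-(2,4,5-trimethoxyphenyl)-4H-chromen-4-one (achiral) | COc1cc(OC)c(-c2cc(=O)c3c(O)c(OC)c(OC)c(OC)c3o2)cc1OC | target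

**Totals**
Total step count: 3. Longest linear sequence: 3 steps (1 → 4 → 6 → 8).

**Steps most likely to fail**

Step 1 (proposed new step, highest risk). The second oxygenation may stall because the acetyl group, once flanked by an ortho trifluoroacetate, twists out of plane. PhI(OCOCF3)2 may also oxidise the acetyl α-position or the electron-rich ring. Fallback (known chemistry, sets out from 5 and returns at 8): the ring-A oxygens are bought instead of made. Aldehyde 5 is condensed (KOH, EtOH, rt) with commercial but more costly 1-(2-hydroxy-3,4,5,6-tetramethoxyphenyl)ethan-1-one F1 to give (E)-1-(2-hydroxy-3,4,5,6-tetramethoxyphenyl)-3-(2,4,5-trimethoxyphenyl)prop-2-en-1-one F2. I2 (cat.)/DMSO at 130 °C closes this to 5,6,7,8-tetramethoxy-2-(2,4,5-trimethoxyphenyl)-4H-chromen-4-one F3. BCl3 (CH2Cl2, −78 to 0 °C) then cleaves only the 5-O-methyl group, which is peri to and chelated by the C4 carbonyl, and gives 8.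

Step 2. The dianion of a 2,6-dihydroxyacetophenone is a sluggish, air-sensitive nucleophile and aldehyde 5 is electron-rich, so conversion may be low. Any flavanone 7 formed on acidification is harmless, because it is the intermediate of step 3. Fallback (sets out from 4 and returns at 8, bypassing step 3): the aldol C–C bond is replaced by a Baker–Venkataraman acyl transfer. Ketone 4 is heated with commercial 2,4,5-trimethoxybenzoyl chloride F4 and DBU in pyridine (80 to 110 °C). O-acylation gives 2-acetyl-3-hydroxy-4,5,6-trimethoxyphenyl 2,4,5-trimethoxybenzoate F5. DBU-mediated O-to-C acyl migration gives 1-(2,6-dihydroxy-3,4,5-trimethoxyphenyl)-3-(2,4,5-trimethoxyphenyl)propane-1,3-dione F6. This cyclodehydrates in the same pot (or on brief H2SO4/AcOH treatment) to 8.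

Step 3. Iodine at 130 °C could iodinate the electron-rich ring B or cleave a methyl ether through HI. Fallback (sets out from 6 and returns at 8): cyclisation and oxidation are separated and iodine is avoided. Chalcone 6 is isomerised with NaOAc in refluxing EtOH to flavanone 7, which is isolated and dehydrogenated with DDQ in refluxing 1,4-dioxane (hydride abstraction at the electron-rich benzylic C2, then loss of the C3 proton) to give 8. This fallback makes no new compound (entry F0).

**Further compounds**
F1 | step 1 | 1-(2-hydroxy-3,4,5,6-tetramethoxyphenyl)ethan-1-one (purchased) | CC(=O)c1c(O)c(OC)c(OC)c(OC)c1OC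
F2 | step 1 | (E)-1-(2-hydroxy-3,4,5,6-tetramethoxyphenyl)-3-(2,4,5-trimethoxyphenyl)prop-2-en-1-one | COc1cc(OC)c(/C=C/C(=O)c2c(O)c(OC)c(OC)c(OC)c2OC)cc1OC
F3 | step 1 | 5,6,7,8-tetramethoxy-2-(2,4,5-trimethoxyphenyl)-4H-chromen-4-one | COc1cc(OC)c(-c2cc(=O)c3c(OC)c(OC)c(OC)c(OC)c3o2)cc1OC
F4 | step 2 | 2,4,5-trimethoxybenzoyl chloride (purchased) | COc1cc(OC)c(C(=O)Cl)cc1OC
F5 | step 2 | 2-acetyl-3-hydroxy-4,5,6-trimethoxyphenyl 2,4,5-trimethoxybenzoate | CC(=O)c1c(O)c(OC)c(OC)c(OC)c1OC(=O)c1cc(OC)c(OC)cc1OC
F6 | step 2 | 1-(2,6-dihydroxy-3,4,5-trimethoxyphenyl)-3-(2,4,5-trimethoxyphenyl)propane-1,3-dione | COc1cc(OC)c(C(=O)CC(=O)c2c(O)c(OC)c(OC)c(OC)c2O)cc1OC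
F0 | step 3 | none | none
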